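**Strategy.** Ring C (O1–C2–C3–C4–C4a–C8a) is cut at C3–C4 and O1–C2. Two features are exploited. The ortho-hydroxyaroyl unit O1–C8a–C4a–C4 of ring A is a salicylaldehyde, and ring A is locally symmetric (oxygens at C5, C7 and C8a, prenyls at C6 and C8), so it derives from symmetric 3,5-diprenylphloroglucinaldehyde. C2 and C3 come from the ethynyl group of a ring B arylacetylene; aldehyde plus alkyne are isomeric with the flavanone. In one flask, rhodium-catalysed chelation-assisted hydroacylation forms C3–C4 (E-2'-hydroxychalcone) and a cinchona thiourea then closes ring C by enantioselective oxa-Michael addition, forming O1–C2 and the 2S centre. The precursors are a methoxymethyl (MOM)-protected salicylaldehyde with one free ortho hydroxyl and a terminal alkyne.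

Key step: step 6

Of the quinine- and quinidine-derived thioureas, the one meant is whichever pseudoenantiomer delivers the phenoxide to the Si face of C-beta (2S product).

**Step 1**
Reactants: 1 2,4,6-trihydroxybenzaldehyde
Product: 2 2,4,6-trihydroxy-3,5-bis(3-methylbut-2-enyl)benzaldehyde
Conditions: prenyl bromide (2.1 equiv), 10% aq KOH, 0 °C to rt; then dilute HCl
Reagents that add atoms: prenyl bromide, CC(C)=CCBr
Why: C-alkylation of a phenolate: in water the oxygens of the polyanion are hydrogen-bonded, so the two equivalent ring carbons C3 and C5 attack prenyl bromide (SN2) and tautomerization restores the arene.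

**Step 2**
Reactants: 2 2,4,6-trihydroxy-3,5-bis(3-methylbut-2-enyl)benzaldehyde
Product: 3 2-hydroxy-4,6-bis(methoxymethoxy)-3,5-bis(3-methylbut-2-enyl)benzaldehyde
Conditions: MOMCl (2.2 equiv), i-Pr2NEt, CH2Cl2, 0 °C
Reagents that add atoms: chloromethyl methyl ether (MOMCl), COCCl
Why: Williamson-type acetal etherification: the 4-hydroxyl and one of the two equivalent ortho hydroxyls react, the last ortho hydroxyl is hydrogen-bonded to the formyl oxygen and should stay free, and the symmetry of 2 allows only one such bis-ether.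

**Step 3**
Reactants: 4 3-bromo-4,5-dihydroxybenzaldehyde
Product: 5 3-bromo-5-hydroxy-4-methoxybenzaldehyde
Conditions: MeI (1.1 equiv), Li2CO3, DMF, 40 °C
Reagents that add atoms: iodomethane, CI
Why: Regioselective Williamson etherification: the 4-hydroxyl, para to the formyl group and ortho to bromine, is the more acidic one and should be the only phenoxide formed by the weak base Li2CO3.

**Step 4**
Reactants: 5 3-bromo-5-hydroxy-4-methoxybenzaldehyde
Product: 6 3-hydroxy-4-methoxy-5-(3-methylbut-2-enyl)benzaldehyde
Conditions: tributyl(3-methylbut-2-enyl)stannane, Pd(PPh3)4 (5 mol%), DMF, 95 °C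
Reagents that add atoms: tributyl(3-methylbut-2-enyl)stannane, CCCC[Sn](CCCC)(CCCC)CC=C(C)C
Why: Migita–Kosugi–Stille coupling: oxidative addition of the aryl bromide to zerovalent palladium, allyl transfer from tin and reductive elimination at the less substituted allyl terminus should give the linear prenyl arene, and the neutral conditions tolerate the free phenol and the aldehyde.

**Step 5**
Reactants: 6 3-hydroxy-4-methoxy-5-(3-methylbut-2-enyl)benzaldehyde
Product: 7 5-ethynyl-2-methoxy-3-(3-methylbut-2-enyl)phenol
Conditions: dimethyl (1-diazo-2-oxopropyl)phosphonate, K2CO3, MeOH, rt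
Reagents that add atoms: dimethyl (1-diazo-2-oxopropyl)phosphonate (Ohira–Bestmann reagent), COP(=O)(OC)C(=[N+]=[N-])C(C)=O
Why: Seyferth–Gilbert homologation with the Ohira–Bestmann reagent: methanolysis frees the diazomethylphosphonate anion, olefination of the aldehyde gives a diazoalkene, and loss of N2 with 1,2-hydride shift gives the terminal alkyne; the phenoxide is meta to the aldehyde and does not deactivate it.

**Step 6**
Reactants: 3 2-hydroxy-4,6-bis(methoxymethoxy)-3,5-bis(3-methylbut-2-enyl)benzaldehyde; 7 5-ethynyl-2-methoxy-3-(3-methylbut-2-enyl)phenol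
Product: 9 (2S)-2-[3-hydroxy-4-methoxy-5-(3-methylbut-2-enyl)phenyl]-5,7-bis(methoxymethoxy)-6,8-bis(3-methylbut-2-enyl)chroman-4-one, via E-chalcone 8 (not isolated)
Conditions: [RhCl(cod)]2 (2.5 mol%), 1,1'-bis(diphenylphosphino)ferrocene (dppf, 5 mol%), Na2CO3 (5 mol%), toluene, 80 °C; then 20 °C, 9-epi-quinine- or 9-epi-quinidine-derived thiourea N-[3,5-bis(trifluoromethyl)phenyl]-N'-(6'-methoxycinchonan-9-yl)thiourea (10 mol%, whichever series gives the 2S flavanone)
Reagents that add atoms: none
Why: The free 2-hydroxyl of 3 binds rhodium as a phenoxide and directs it into the formyl C–H bond to give a five-membered acyl rhodium hydride chelate; syn hydrometalation of the terminal alkyne of 7 with rhodium on the unhindered terminal carbon, then C–C reductive elimination, should give E-chalcone 8 and with it the C3–C4 bond. The closest known reactions are the rhodium-catalysed coupling of salicylaldehydes with alkynes to 2-alkenoylphenols, its tandem variant with oxa-Michael closure to chroman-4-ones, and the cinchona thiourea-catalysed cyclization of 2'-hydroxychalcones to flavanones. Ring C closes by 6-endo-trig oxa-Michael addition of the 2'-phenoxide to C-beta, which forms O1–C2. The C2 stereocentre is set by the catalyst: the thiourea binds the enone carbonyl while the protonated quinuclidine holds the phenoxide, so that with the required pseudoenantiomer oxygen is delivered to the Si face and 2S should result. The step needs linear regiochemistry and reaction at the alkyne in preference to the three prenyl alkenes, which the sterically biased terminal arylalkyne and the inertness of trisubstituted alkenes to insertion should secure; it also needs a slow uncatalysed cyclization, which MOM protection of the second ortho oxygen should secure while leaving a single hydroxyl able to close.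

**Step 7**
Reactants: 9 (2S)-2-[3-hydroxy-4-methoxy-5-(3-methylbut-2-enyl)phenyl]-5,7-bis(methoxymethoxy)-6,8-bis(3-methylbut-2-enyl)chroman-4-one
Product: 10 isoamoritin, (2S)-5,7-dihydroxy-2-[3-hydroxy-4-methoxy-5-(3-methylbut-2-enyl)phenyl]-6,8-bis(3-methylbut-2-enyl)chroman-4-one
Conditions: 3 M aq HCl, MeOH, 50 °C
Reagents that add atoms: none
Why: Acid-catalysed acetal methanolysis of both MOM ethers; ring opening of a flavanone needs base, so the C2 centre should be retained, and dilute acid at moderate temperature should leave the trisubstituted prenyl alkenes untouched.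

**Compound list**
1 | 2,4,6-trihydroxybenzaldehyde | O=Cc1c(O)cc(O)cc1O | starting material
2 | 2,4,6-trihydroxy-3,5-bis(3-methylbut-2-enyl)benzaldehyde | O=Cc1c(O)c(CC=C(C)C)c(O)c(CC=C(C)C)c1O | intermediate
3 | 2-hydroxy-4,6-bis(methoxymethoxy)-3,5-bis(3-methylbut-2-enyl)benzaldehyde | O=Cc1c(O)c(CC=C(C)C)c(OCOC)c(CC=C(C)C)c1OCOC | intermediate
4 | 3-bromo-4,5-dihydroxybenzaldehyde | O=Cc1cc(O)c(O)c(Br)c1 | starting material
5 | 3-bromo-5-hydroxy-4-methoxybenzaldehyde | O=Cc1cc(O)c(OC)c(Br)c1 | intermediate
6 | 3-hydroxy-4-methoxy-5-(3-methylbut-2-enyl)benzaldehyde | O=Cc1cc(O)c(OC)c(CC=C(C)C)c1 | intermediate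
7 | 5-ethynyl-2-methoxy-3-(3-methylbut-2-enyl)phenol | C#Cc1cc(O)c(OC)c(CC=C(C)C)c1 | intermediate
8 | (E)-1-[2-hydroxy-4,6-bis(methoxymethoxy)-3,5-bis(3-methylbut-2-enyl)phenyl]-3-[3-hydroxy-4-methoxy-5-(3-methylbut-2-enyl)phenyl]prop-2-en-1-one | COc1c(O)cc(/C=C/C(=O)c2c(O)c(CC=C(C)C)c(OCOC)c(CC=C(C)C)c2OCOC)cc1CC=C(C)C | intermediate
9 | (2S)-2-[3-hydroxy-4-methoxy-5-(3-methylbut-2-enyl)phenyl]-5,7-bis(methoxymethoxy)-6,8-bis(3-methylbut-2-enyl)chroman-4-one | COc1c(O)cc([C@@H]2CC(=O)c3c(OCOC)c(CC=C(C)C)c(OCOC)c(CC=C(C)C)c3O2)cc1CC=C(C)C | intermediate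
10 | isoamoritin | COc1c(O)cc([C@@H]2CC(=O)c3c(O)c(CC=C(C)C)c(O)c(CC=C(C)C)c3O2)cc1CC=C(C)C | target

**Step count.** Total: 7 steps. Longest linear sequence: 5 steps (steps 3, 4, 5, 6, 7, from compound 4).

**Steps most likely to fail**

1. Step 6. Hydrometalation may place rhodium on the internal alkyne carbon and give the branched enone, the terminal alkyne may oligomerize, and the crowded acyl rhodium hydride may decarbonylate. The oxa-Michael closure may also be reversible or show weak facial selectivity, which would erode the enantiomeric purity. The fallback uses the doubly activated oxa-Michael acceptor; it sets out from 3 and 6 and comes back at 9. Addition of the lithium enolate of allyl acetate (LiN(i-Pr)2, THF, −78 °C, excess) to 3 would give the allyl beta-hydroxy ester F1. Dess–Martin oxidation would give the allyl beta-keto ester F2. Knoevenagel condensation with aldehyde 6 (piperidine, AcOH, toluene, molecular sieves) would give the alkylidene beta-keto ester F3. The cinchona thiourea catalyst (pseudoenantiomer as required for 2S) at −25 °C in toluene should close this acceptor to the allyl (2S)-4-oxochroman-3-carboxylate F4. Pd(PPh3)4 with morpholine at rt would then remove the allyl group, and the beta-keto acid would lose CO2 to give 9.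

2. Step 1. Over-alkylation to dearomatized geminal diprenyl dienones, O-alkylation and incomplete second alkylation may leave little of 2. The fallback puts the prenyl groups on by cross-coupling; it sets out from 1 and comes back at 3. Bis-protection of 1 (MOMCl, i-Pr2NEt, CH2Cl2) would give 2-hydroxy-4,6-bis(methoxymethoxy)benzaldehyde F5. Double iodination at the two activated ring positions (N-iodosuccinimide, DMF) would give the 3,5-diiodide F6. Twofold Stille coupling with tributyl(3-methylbut-2-enyl)stannane (Pd(PPh3)4, DMF, 90 °C) would give 3.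

3. Step 7. Under acid, the freed phenols may add across the neighbouring prenyl double bonds to form dimethylchroman rings, or the alkenes may add HCl or methanol, before the hindered 7-O-MOM group is gone. The fallback changes to fluoride-labile protection; it sets out from 2 and comes back at 10. Silylation of 2 (TBSCl, imidazole, DMF) would give the bis-silyl ether aldehyde F7, with the chelated ortho hydroxyl left free. The conditions of step 6 with 7 would lead through the E-chalcone bis-silyl ether F8 (not isolated) to the (2S)-flavanone bis-silyl ether F9. HF·pyridine in THF/pyridine at 0 °C would give 10 without acid strong enough to touch the prenyl groups and without base that could open ring C.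

**Further compounds**
F1 | step 6 | allyl 3-hydroxy-3-[2-hydroxy-4,6-bis(methoxymethoxy)-3,5-bis(3-methylbut-2-enyl)phenyl]propanoate (racemic) | C=CCOC(=O)CC(O)c1c(O)c(CC=C(C)C)c(OCOC)c(CC=C(C)C)c1OCOC
F2 | step 6 | allyl 3-[2-hydroxy-4,6-bis(methoxymethoxy)-3,5-bis(3-methylbut-2-enyl)phenyl]-3-oxopropanoate | C=CCOC(=O)CC(=O)c1c(O)c(CC=C(C)C)c(OCOC)c(CC=C(C)C)c1OCOC
F3 | step 6 | allyl 2-[2-hydroxy-4,6-bis(methoxymethoxy)-3,5-bis(3-methylbut-2-enyl)benzoyl]-3-[3-hydroxy-4-methoxy-5-(3-methylbut-2-enyl)phenyl]prop-2-enoate (E/Z mixture) | C=CCOC(=O)C(=Cc1cc(O)c(OC)c(CC=C(C)C)c1)C(=O)c1c(O)c(CC=C(C)C)c(OCOC)c(CC=C(C)C)c1OCOC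
F4 | step 6 | allyl (2S)-2-[3-hydroxy-4-methoxy-5-(3-methylbut-2-enyl)phenyl]-5,7-bis(methoxymethoxy)-6,8-bis(3-methylbut-2-enyl)-4-oxochroman-3-carboxylate (C3 epimers) | COc1c(O)cc([C@@H]2C(C(=O)OCC=C)C(=O)c3c(OCOC)c(CC=C(C)C)c(OCOC)c(CC=C(C)C)c3O2)cc1CC=C(C)C
F5 | step 1 | 2-hydroxy-4,6-bis(methoxymethoxy)benzaldehyde | O=Cc1c(O)cc(OCOC)cc1OCOC
F6 | step 1 | 2-hydroxy-3,5-diiodo-4,6-bis(methoxymethoxy)benzaldehyde | O=Cc1c(O)c(I)c(OCOC)c(I)c1OCOC
F7 | step 7 | 4,6-bis(tert-butyldimethylsilyloxy)-2-hydroxy-3,5-bis(3-methylbut-2-enyl)benzaldehyde | O=Cc1c(O)c(CC=C(C)C)c(O[Si](C)(C)C(C)(C)C)c(CC=C(C)C)c1O[Si](C)(C)C(C)(C)C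
F8 | step 7 | (E)-1-[4,6-bis(tert-butyldimethylsilyloxy)-2-hydroxy-3,5-bis(3-methylbut-2-enyl)phenyl]-3-[3-hydroxy-4-methoxy-5-(3-methylbut-2-enyl)phenyl]prop-2-en-1-one | COc1c(O)cc(/C=C/C(=O)c2c(O)c(CC=C(C)C)c(O[Si](C)(C)C(C)(C)C)c(CC=C(C)C)c2O[Si](C)(C)C(C)(C)C)cc1CC=C(C)C
F9 | step 7 | (2S)-5,7-bis(tert-butyldimethylsilyloxy)-2-[3-hydroxy-4-methoxy-5-(3-methylbut-2-enyl)phenyl]-6,8-bis(3-methylbut-2-enyl)chroman-4-one | COc1c(O)cc([C@@H]2CC(=O)c3c(O[Si](C)(C)C(C)(C)C)c(CC=C(C)C)c(O[Si](C)(C)C(C)(C)C)c(CC=C(C)C)c3O2)cc1CC=C(C)C
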